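**Plan**

- All fifteen hydroxyls are carried as methyl ethers. Four diaryl ether bonds (F–E, E–D, C–B, B–A) are cut between a phenol oxygen and the doubly oxygen-flanked carbon of the next ring, which arrives as 4-fluoro-3,5-dimethoxybenzaldehyde (formyl = latent OH). The fifth (C–D) is cut between the hindered ring C oxygen and an aryne carbon of ring D.
- Forward: F → E–F → D–E–F by two SNAr/Baeyer–Villiger rounds, then the ring D phenol is turned into a 2-(trimethylsilyl)aryl triflate. Ring C is made separately as a catechol.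
- Enabling feature: ring C has two adjacent ether oxygens. The one on the carbon next to ring C's only C–H is bonded to the ring B carbon that lies between two oxygen-bearing carbons. The other, next to an oxygen-bearing carbon, is bonded to a ring D carbon with C–H on both sides. A catechol can therefore be joined in one flask to an SNAr electrophile and then to an aryne.
- After that union the ring B formyl group is converted to OH, ring A is added by the same SNAr/Baeyer–Villiger pair, and all methyl ethers are cleaved.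
- Stereochemistry: none to set; the target is achiral.

Key step: step 10

Remark: the target has no stereogenic element, so no step needs stereocontrol; rings are lettered A–F along the chain (A = 2,4,6-trihydroxyphenyl end, F = 3,4,5-trihydroxyphenyl end); the mixed aryl borates formed in step 14 before hydrolysis are not a single compound and carry no number.

**Route**

Step 1
Reactants: 1 syringaldehyde (4-hydroxy-3,5-dimethoxybenzaldehyde)
Product: 3 4-fluoro-3,5-dimethoxybenzaldehyde, via aryloxyimidazolium bifluoride 2 (not isolated)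
Conditions: PhenoFluor (1.2 equiv), CsF (3 equiv), toluene, 110 °C
Reagents that add atoms: PhenoFluor, CC(C)c1cccc(C(C)C)c1N1C=CN(c2c(C(C)C)cccc2C(C)C)C1(F)F; cesium fluoride, [Cs+].[F-] (shared fluoride pool)
Why: Phenol deoxyfluorination: 1 condenses with the difluoroimidazoline to salt 2, whose bifluoride delivers fluoride to the ipso carbon in a concerted nucleophilic aromatic substitution that the para formyl group accelerates and that the small nucleophile should tolerate despite the two ortho methoxyls.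

Step 2
Reactants: 4 3,4,5-trimethoxyphenol; 3 4-fluoro-3,5-dimethoxybenzaldehyde
Product: 5 3,5-dimethoxy-4-(3,4,5-trimethoxyphenoxy)benzaldehyde (E–F aldehyde)
Conditions: Cs2CO3, DMAc, 120 °C, Ar
Reagents that add atoms: none
Why: Nucleophilic aromatic substitution (addition–elimination through a Meisenheimer complex) of an unhindered, electron-rich phenoxide para to the formyl group, the classical entry to 4-aryloxybenzaldehydes from 4-fluorobenzaldehydes.

Step 3
Reactants: 5 E–F aldehyde
Product: 7 3,5-dimethoxy-4-(3,4,5-trimethoxyphenoxy)phenol (E–F phenol), via E–F aryl formate 6 (not isolated)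
Conditions: mCPBA, CH2Cl2, 0 °C to rt; aq Na2S2O3/NaHCO3 wash; then cat. K2CO3, MeOH, rt
Reagents that add atoms: 3-chloroperoxybenzoic acid, O=C(OO)c1cccc(Cl)c1
Why: Baeyer–Villiger (Dakin-type) oxidation in which the electron-rich aryl group migrates to give formate 6, methanolysed under catalytic base; this is the standard conversion of 4-aryloxy- and polymethoxybenzaldehydes into phenols, and the peracid is removed before the oxidizable phenol is released.

Step 4
Reactants: 7 E–F phenol; 3 4-fluoro-3,5-dimethoxybenzaldehyde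
Product: 8 3,5-dimethoxy-4-[3,5-dimethoxy-4-(3,4,5-trimethoxyphenoxy)phenoxy]benzaldehyde (D–E–F aldehyde)
Conditions: Cs2CO3, DMAc, 120 °C, Ar
Reagents that add atoms: none
Why: Second nucleophilic aromatic substitution of the same type as step 2; the phenoxide of 7 has hydrogen on both ortho positions and the ether and methoxyl groups are inert to carbonate.

Step 5
Reactants: 8 D–E–F aldehyde
Product: 10 3,5-dimethoxy-4-[3,5-dimethoxy-4-(3,4,5-trimethoxyphenoxy)phenoxy]phenol (D–E–F phenol), via D–E–F aryl formate 9 (not isolated)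
Conditions: mCPBA, CH2Cl2, 0 °C to rt; aq Na2S2O3/NaHCO3 wash; then cat. K2CO3, MeOH, rt
Reagents that add atoms: 3-chloroperoxybenzoic acid, O=C(OO)c1cccc(Cl)c1
Why: Baeyer–Villiger oxidation and formate methanolysis as in step 3, now on the trimer.

Step 6
Reactants: 10 D–E–F phenol
Product: 11 2-bromo-3,5-dimethoxy-4-[3,5-dimethoxy-4-(3,4,5-trimethoxyphenoxy)phenoxy]phenol
Conditions: NBS (1.0 equiv), CH2Cl2, −78 to 0 °C
Reagents that add atoms: N-bromosuccinimide, O=C1CCC(=O)N1Br
Why: Electrophilic aromatic bromination; the free phenol ring is the most activated of the three, its two open positions (ortho to OH, ortho and para to methoxyls) are equivalent, so one equivalent of NBS at low temperature should give the mono-ortho-bromide.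

Step 7
Reactants: 11 ortho-bromophenol
Product: 15 3,5-dimethoxy-4-[3,5-dimethoxy-4-(3,4,5-trimethoxyphenoxy)phenoxy]-2-(trimethylsilyl)phenyl trifluoromethanesulfonate (D–E–F silyl triflate), via aryl trimethylsilyl ether 12 (not isolated), via aryllithium 13 (not isolated), via lithium 2-silylphenoxide 14 (not isolated)
Conditions: HMDS, THF, 70 °C, evaporate; n-BuLi (1.05 equiv), THF, −78 °C; then Tf2O, −78 °C
Reagents that add atoms: hexamethyldisilazane, C[Si](C)(C)N[Si](C)(C)C; trifluoromethanesulfonic anhydride, O=S(=O)(OS(=O)(=O)C(F)(F)F)C(F)(F)F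
Why: O-silylation, bromine–lithium exchange and retro-Brook 1,3-O→C silyl migration put the silyl group exactly where bromine stood, and the freed phenoxide is triflated, the standard route to 2-(trimethylsilyl)aryl triflates; halogen–metal exchange at −78 °C outruns deprotonation of the other rings.

Step 8
Reactants: 4 3,4,5-trimethoxyphenol
Product: 17 6-hydroxy-2,3,4-trimethoxybenzaldehyde, via salicyl alcohol 16 (not isolated)
Conditions: MgCl2, Et3N, paraformaldehyde, MeCN, reflux; aq HCl work-up
Reagents that add atoms: paraformaldehyde (as formaldehyde), C=O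
Why: Magnesium-mediated ortho-formylation of a phenol: the magnesium phenoxide directs formaldehyde to an ortho carbon (both are equivalent) and the benzylic alkoxide of 16 is oxidized to the aldehyde by hydride transfer to a second formaldehyde.

Step 9
Reactants: 17 6-hydroxy-2,3,4-trimethoxybenzaldehyde
Product: 19 3,4,5-trimethoxybenzene-1,2-diol (ring C catechol), via hydroxyaryl formate 18 (not isolated)
Conditions: 30% aq H2O2, NaOH, THF–H2O, 0 °C, Ar; then aq HCl
Reagents that add atoms: hydrogen peroxide, OO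
Why: Dakin oxidation of an ortho-hydroxybenzaldehyde, in which hydroperoxide adds to the formyl group, the electron-rich aryl migrates and formate 18 is saponified in situ, so the formyl carbon is replaced by the methoxyl-flanked hydroxyl; air is excluded to protect the electron-rich catechol.

Step 10
Reactants: 19 3,4,5-trimethoxybenzene-1,2-diol; 3 4-fluoro-3,5-dimethoxybenzaldehyde; 15 D–E–F silyl triflate
Product: 22 permethylated B–C–D–E–F pentamer aldehyde, via B–C hydroxy diaryl ether 20 (not isolated), via D–E–F aryne 21 (not isolated)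
Conditions: 19 and 3 (1.0 equiv each), Cs2CO3 (1.5 equiv), degassed MeCN, 90 °C (sealed), Ar; then rt, 15 (1.1 equiv), CsF (3 equiv), rt to 40 °C
Reagents that add atoms: none
Why: Carbonate forms the catechol monoanion, whose oxygen beside the ring C–H adds para to the formyl group of 3 and expels fluoride through a Meisenheimer complex to give phenoxide 20; the other oxygen, next to a methoxyl, is poorly placed to attack a fluoride-bearing carbon that itself lies between two methoxyls, and the less crowded ether is also the thermodynamically preferred one should the aryl group shuttle between the two oxygens (Smiles-type) at 90 °C. Fluoride then removes the trimethylsilyl group of 15, triflate departs, and aryne 21 is captured by the hindered phenoxide of 20 at the aryne carbon remote from the neighbouring methoxyl, the aryl anion being protonated by hydrogencarbonate or acetonitrile. The closest known reaction types are the phenoxide SNAr on 4-fluorobenzaldehydes and the fluoride-induced O-arylation of phenols by 2-(trimethylsilyl)aryl triflates, run here one after the other in acetonitrile, the usual medium for the second. No ring closes and no stereocentre forms. The step needs site selectivity between the two catechol oxygens, secured by the H versus OMe neighbour meeting a doubly flanked C–F carbon, and regioselectivity of aryne capture, secured by the methoxyl adjacent to the triple bond, which polarizes it so that the nucleophile enters at the distal carbon. The formyl group is left intact as the latent ring B phenol.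

Step 11
Reactants: 22 pentamer aldehyde
Product: 24 permethylated B–C–D–E–F pentamer phenol (free OH on ring B), via pentamer aryl formate 23 (not isolated)
Conditions: mCPBA (1.1 equiv), CH2Cl2, 0 °C; aq Na2S2O3/NaHCO3 wash; then cat. K2CO3, MeOH, rt
Reagents that add atoms: 3-chloroperoxybenzoic acid, O=C(OO)c1cccc(Cl)c1
Why: Baeyer–Villiger oxidation and formate methanolysis as in step 3; a slight excess of peracid at 0 °C keeps oxidation of the electron-rich rings behind the much faster aldehyde oxidation.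

Step 12
Reactants: 24 pentamer phenol; 3 4-fluoro-3,5-dimethoxybenzaldehyde
Product: 25 permethylated A–F hexamer aldehyde (ring A = 4-formyl-2,6-dimethoxyphenyl)
Conditions: Cs2CO3, DMAc, 120 °C, Ar
Reagents that add atoms: none
Why: Nucleophilic aromatic substitution as in step 2; the ring B phenoxide has hydrogen on both ortho positions and should behave like 7.

Step 13
Reactants: 25 hexamer aldehyde
Product: 27 permethylated A–F hexamer phenol (ring A = 4-hydroxy-2,6-dimethoxyphenyl), via hexamer aryl formate 26 (not isolated)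
Conditions: mCPBA (1.1 equiv), CH2Cl2, 0 °C; aq Na2S2O3/NaHCO3 wash; then cat. K2CO3, MeOH, rt
Reagents that add atoms: 3-chloroperoxybenzoic acid, O=C(OO)c1cccc(Cl)c1
Why: Baeyer–Villiger oxidation and formate methanolysis as in steps 3 and 11, installing the last oxygen of ring A.

Step 14
Reactants: 27 hexamer phenol
Product: 28 CNP0270681.0 (target)
Conditions: BBr3 (30 equiv), CH2Cl2, −78 °C to rt, Ar; MeOH then H2O at 0 °C; degassed reverse-phase purification
Reagents that add atoms: none
Why: Lewis-acid ether cleavage in which BBr3 coordinates each methoxyl oxygen and bromide removes the methyl group by SN2, while the diaryl ether C–O bonds offer no sp3 carbon and should stay intact; hydrolysis of the aryl borates frees the fifteen hydroxyls.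

**Compound list**

1 | syringaldehyde (4-hydroxy-3,5-dimethoxybenzaldehyde) | COc1cc(C=O)cc(OC)c1O | starting material
2 | 2-(4-formyl-2,6-dimethoxyphenoxy)-1,3-bis(2,6-diisopropylphenyl)imidazolium hydrogen difluoride | O=Cc1cc(OC)c(OC2=[N+](c3c(C(C)C)cccc3C(C)C)C=CN2c2c(C(C)C)cccc2C(C)C)c(OC)c1.[F-].F | intermediate
3 | 4-fluoro-3,5-dimethoxybenzaldehyde | COc1cc(C=O)cc(OC)c1F | intermediate
4 | 3,4,5-trimethoxyphenol | COc1cc(O)cc(OC)c1OC | starting material
5 | 3,5-dimethoxy-4-(3,4,5-trimethoxyphenoxy)benzaldehyde | O=Cc1cc(OC)c(Oc2cc(OC)c(OC)c(OC)c2)c(OC)c1 | intermediate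
6 | 3,5-dimethoxy-4-(3,4,5-trimethoxyphenoxy)phenyl formate | O=COc1cc(OC)c(Oc2cc(OC)c(OC)c(OC)c2)c(OC)c1 | intermediate
7 | 3,5-dimethoxy-4-(3,4,5-trimethoxyphenoxy)phenol | Oc1cc(OC)c(Oc2cc(OC)c(OC)c(OC)c2)c(OC)c1 | intermediate
8 | 3,5-dimethoxy-4-[3,5-dimethoxy-4-(3,4,5-trimethoxyphenoxy)phenoxy]benzaldehyde | O=Cc1cc(OC)c(Oc2cc(OC)c(Oc3cc(OC)c(OC)c(OC)c3)c(OC)c2)c(OC)c1 | intermediate
9 | 3,5-dimethoxy-4-[3,5-dimethoxy-4-(3,4,5-trimethoxyphenoxy)phenoxy]phenyl formate | O=COc1cc(OC)c(Oc2cc(OC)c(Oc3cc(OC)c(OC)c(OC)c3)c(OC)c2)c(OC)c1 | intermediate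
10 | 3,5-dimethoxy-4-[3,5-dimethoxy-4-(3,4,5-trimethoxyphenoxy)phenoxy]phenol | Oc1cc(OC)c(Oc2cc(OC)c(Oc3cc(OC)c(OC)c(OC)c3)c(OC)c2)c(OC)c1 | intermediate
11 | 2-bromo-3,5-dimethoxy-4-[3,5-dimethoxy-4-(3,4,5-trimethoxyphenoxy)phenoxy]phenol | Oc1cc(OC)c(Oc2cc(OC)c(Oc3cc(OC)c(OC)c(OC)c3)c(OC)c2)c(OC)c1Br | intermediate
12 | trimethylsilyl ether of 11 | C[Si](C)(C)Oc1cc(OC)c(Oc2cc(OC)c(Oc3cc(OC)c(OC)c(OC)c3)c(OC)c2)c(OC)c1Br | intermediate
13 | 2-lithio aryl trimethylsilyl ether (lithium in place of bromine in 12) | C[Si](C)(C)Oc1cc(OC)c(Oc2cc(OC)c(Oc3cc(OC)c(OC)c(OC)c3)c(OC)c2)c(OC)c1[Li] | intermediate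
14 | lithium 3,5-dimethoxy-4-[3,5-dimethoxy-4-(3,4,5-trimethoxyphenoxy)phenoxy]-2-(trimethylsilyl)phenoxide | [Li+].[O-]c1cc(OC)c(Oc2cc(OC)c(Oc3cc(OC)c(OC)c(OC)c3)c(OC)c2)c(OC)c1[Si](C)(C)C | intermediate
15 | 3,5-dimethoxy-4-[3,5-dimethoxy-4-(3,4,5-trimethoxyphenoxy)phenoxy]-2-(trimethylsilyl)phenyl trifluoromethanesulfonate | C[Si](C)(C)c1c(OC)c(Oc2cc(OC)c(Oc3cc(OC)c(OC)c(OC)c3)c(OC)c2)c(OC)cc1OS(=O)(=O)C(F)(F)F | intermediate
16 | 2-(hydroxymethyl)-3,4,5-trimethoxyphenol (present as magnesium salt) | OCc1c(O)cc(OC)c(OC)c1OC | intermediate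
17 | 6-hydroxy-2,3,4-trimethoxybenzaldehyde | O=Cc1c(O)cc(OC)c(OC)c1OC | intermediate
18 | 6-hydroxy-2,3,4-trimethoxyphenyl formate | O=COc1c(O)cc(OC)c(OC)c1OC | intermediate
19 | 3,4,5-trimethoxybenzene-1,2-diol | COc1cc(O)c(O)c(OC)c1OC | intermediate
20 | 4-(2-hydroxy-3,4,5-trimethoxyphenoxy)-3,5-dimethoxybenzaldehyde (present as cesium phenoxide) | O=Cc1cc(OC)c(Oc2cc(OC)c(OC)c(OC)c2O)c(OC)c1 | intermediate
21 | 3,5-dimethoxy-4-[3,5-dimethoxy-4-(3,4,5-trimethoxyphenoxy)phenoxy]-1,2-didehydrobenzene (aryne) | COC1=C(Oc2cc(OC)c(Oc3cc(OC)c(OC)c(OC)c3)c(OC)c2)C(OC)=CC#C1 | intermediate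
22 | 3,5-dimethoxy-4-[3,4,5-trimethoxy-2-{3,5-dimethoxy-4-[3,5-dimethoxy-4-(3,4,5-trimethoxyphenoxy)phenoxy]phenoxy}phenoxy]benzaldehyde (B–C–D–E–F pentamer aldehyde) | O=Cc1cc(OC)c(Oc2cc(OC)c(OC)c(OC)c2Oc2cc(OC)c(Oc3cc(OC)c(Oc4cc(OC)c(OC)c(OC)c4)c(OC)c3)c(OC)c2)c(OC)c1 | intermediate
23 | pentamer aryl formate (OCHO in place of CHO of 22) | O=COc1cc(OC)c(Oc2cc(OC)c(OC)c(OC)c2Oc2cc(OC)c(Oc3cc(OC)c(Oc4cc(OC)c(OC)c(OC)c4)c(OC)c3)c(OC)c2)c(OC)c1 | intermediate
24 | pentamer phenol (OH in place of CHO of 22) | Oc1cc(OC)c(Oc2cc(OC)c(OC)c(OC)c2Oc2cc(OC)c(Oc3cc(OC)c(Oc4cc(OC)c(OC)c(OC)c4)c(OC)c3)c(OC)c2)c(OC)c1 | intermediate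
25 | A–F hexamer aldehyde (24 O-arylated on ring B by a 4-formyl-2,6-dimethoxyphenyl group) | O=Cc1cc(OC)c(Oc2cc(OC)c(Oc3cc(OC)c(OC)c(OC)c3Oc3cc(OC)c(Oc4cc(OC)c(Oc5cc(OC)c(OC)c(OC)c5)c(OC)c4)c(OC)c3)c(OC)c2)c(OC)c1 | intermediate
26 | hexamer aryl formate (OCHO in place of CHO of 25) | O=COc1cc(OC)c(Oc2cc(OC)c(Oc3cc(OC)c(OC)c(OC)c3Oc3cc(OC)c(Oc4cc(OC)c(Oc5cc(OC)c(OC)c(OC)c5)c(OC)c4)c(OC)c3)c(OC)c2)c(OC)c1 | intermediate
27 | hexamer phenol, tetradeca-O-methyl ether of the target (free OH para on ring A) | Oc1cc(OC)c(Oc2cc(OC)c(Oc3cc(OC)c(OC)c(OC)c3Oc3cc(OC)c(Oc4cc(OC)c(Oc5cc(OC)c(OC)c(OC)c5)c(OC)c4)c(OC)c3)c(OC)c2)c(OC)c1 | intermediate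
28 | CNP0270681.0 (achiral) | Oc1cc(O)c(Oc2cc(O)c(Oc3cc(O)c(O)c(O)c3Oc3cc(O)c(Oc4cc(O)c(Oc5cc(O)c(O)c(O)c5)c(O)c4)c(O)c3)c(O)c2)c(O)c1 | target

**Count and risks**

Total steps: 14. Longest linear sequence: 12 steps (1 → 3 → 5 → 7 → 8 → 10 → 11 → 15 → 22 → 24 → 25 → 27 → 28; steps 1–7 and 10–14). Steps 8 and 9 form the short ring C branch.

Steps most likely to fail:

1. Step 10. The wrong catechol oxygen may attack 3, or both may; the catechol anion may be oxidized to the ortho-quinone; the aryne may be diverted by the formyl group. The fallback distinguishes the two ring C oxygens by the order in which they are unveiled, not by sterics. It sets out from 17. Benzylation (BnBr, K2CO3, DMF) should give 6-(benzyloxy)-2,3,4-trimethoxybenzaldehyde F1. Baeyer–Villiger oxidation (mCPBA, CH2Cl2) should give 6-(benzyloxy)-2,3,4-trimethoxyphenyl formate F2, and methanolysis (cat. K2CO3, MeOH) 6-(benzyloxy)-2,3,4-trimethoxyphenol F3, in which only the hindered oxygen is free. Aryne O-arylation of F3 with 15 (CsF, MeCN, rt, via aryne 21) should give 1-(benzyloxy)-3,4,5-trimethoxy-2-{3,5-dimethoxy-4-[3,5-dimethoxy-4-(3,4,5-trimethoxyphenoxy)phenoxy]phenoxy}benzene F4, with no aldehyde present. Hydrogenolysis (H2, Pd/C, EtOAc) should free the less hindered oxygen as 3,4,5-trimethoxy-2-{3,5-dimethoxy-4-[3,5-dimethoxy-4-(3,4,5-trimethoxyphenoxy)phenoxy]phenoxy}phenol F5. SNAr of F5 on 3 (Cs2CO3, DMAc, 120 °C) then rejoins the route at 22.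

2. Step 14. The last, mutually chelated methyl ethers may cleave incompletely, and the free pentadecaphenol may be lost to air oxidation during isolation. The fallback sets out from 27. The ethers are cleaved with the hard acid/soft nucleophile pair AlCl3–EtSH in CH2Cl2. The crude polyphenol is acetylated at once (Ac2O, pyridine, cat. DMAP) to the pentadecaacetate of the target F6, which is air-stable and can be chromatographed on silica; under-cleaved material is removed or recycled at this point. Acid methanolysis (HCl in degassed MeOH, Ar) followed by evaporation rejoins the route at 28.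

3. Step 1. Condensation with the bulky reagent and ipso substitution may both be slow at a carbon between two methoxyls, so that reagent hydrolysis competes. The fallback sets out from 1. Sulfuryl fluoride and Et3N in CH2Cl2 should give the isolable 4-formyl-2,6-dimethoxyphenyl fluorosulfonate F7. Anhydrous tetramethylammonium fluoride in DMF (25–80 °C) should then displace fluorosulfate by a stepwise SNAr para to the formyl group; attack of fluoride at sulfur only regenerates F7, so heating is affordable. The route is rejoined at 3.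

**Further compounds**

F1 | step 10 | 6-(benzyloxy)-2,3,4-trimethoxybenzaldehyde | O=Cc1c(OCc2ccccc2)cc(OC)c(OC)c1OC
F2 | step 10 | 6-(benzyloxy)-2,3,4-trimethoxyphenyl formate | O=COc1c(OCc2ccccc2)cc(OC)c(OC)c1OC
F3 | step 10 | 6-(benzyloxy)-2,3,4-trimethoxyphenol | Oc1c(OCc2ccccc2)cc(OC)c(OC)c1OC
F4 | step 10 | 1-(benzyloxy)-3,4,5-trimethoxy-2-{3,5-dimethoxy-4-[3,5-dimethoxy-4-(3,4,5-trimethoxyphenoxy)phenoxy]phenoxy}benzene | COc1cc(OCc2ccccc2)c(Oc2cc(OC)c(Oc3cc(OC)c(Oc4cc(OC)c(OC)c(OC)c4)c(OC)c3)c(OC)c2)c(OC)c1OC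
F5 | step 10 | 3,4,5-trimethoxy-2-{3,5-dimethoxy-4-[3,5-dimethoxy-4-(3,4,5-trimethoxyphenoxy)phenoxy]phenoxy}phenol | COc1cc(O)c(Oc2cc(OC)c(Oc3cc(OC)c(Oc4cc(OC)c(OC)c(OC)c4)c(OC)c3)c(OC)c2)c(OC)c1OC
F6 | step 14 | pentadecaacetate of the target | CC(=O)Oc1cc(OC(C)=O)c(Oc2cc(OC(C)=O)c(Oc3cc(OC(C)=O)c(OC(C)=O)c(OC(C)=O)c3Oc3cc(OC(C)=O)c(Oc4cc(OC(C)=O)c(Oc5cc(OC(C)=O)c(OC(C)=O)c(OC(C)=O)c5)c(OC(C)=O)c4)c(OC(C)=O)c3)c(OC(C)=O)c2)c(OC(C)=O)c1
F7 | step 1 | 4-formyl-2,6-dimethoxyphenyl fluorosulfonate | COc1cc(C=O)cc(OC)c1OS(=O)(=O)F
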